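**Retrosynthetic overview**

- The target is (2S)-5,7-dihydroxy-4'-methoxy-8,3'-diprenylflavanone (14). In ring C the fragment O1–C8a–C4a–C4, carried by ring A, is a latent ortho-quinone methide heterodiene, and C2–C3 with its 4-methoxy-3-prenylphenyl group (ring B) is an electron-rich styrene. O1–C2 and C3–C4 are therefore cut together as a polarity-matched inverse-demand hetero-[4+2].
- C4 enters already oxygenated, as a methoxy group on the methide carbon (salicylaldehyde 4 plus trimethyl orthoformate). A C4 methylene could not be oxidized later (DDQ-type hydride abstraction) without touching the C8 prenyl CH2, which is benzylic to the same ring A and allylic as well. The methoxy group also stabilizes the methide. After the cycloaddition, C4–OMe is hydrolysed and oxidized to the ketone, and the silyl ethers are removed.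
- Ring A arm: C-prenylation of 2,4,6-trihydroxybenzaldehyde, then silylation of O4 and O6, which leaves free only the phenol between CHO and prenyl (future O1 next to the C8 prenyl). Ring B arm: methylenation of 3-bromo-4-methoxybenzaldehyde, then aryl Grignard/copper prenylation.
- Ring order: rings A and B are bought as arenes. Ring C is the only ring made, closed in step 5, which also sets C2, the only stereocentre of the target.

Key step: step 5

Assumption: the sense of induction of the chiral acid in step 5 cannot be assigned with certainty for this substrate class; the catalyst is defined as the enantiomer that gives the 2S series, as checked in a first run.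

**Route**

Step 1
Reactants: 1 2,4,6-trihydroxybenzaldehyde; 2 prenyl bromide
Product: 3 2,4,6-trihydroxy-3-(3-methylbut-2-en-1-yl)benzaldehyde
Conditions: DBU (1.1 equiv), THF, 0 °C to rt
Reagents that add atoms: none
Why: Base-mediated C-alkylation of a phloroglucinol-type phenoxide (a vinylogous enolate) with a soft allylic bromide is known for acylphloroglucinols; the two open ring carbons of 1 are equivalent, so a single mono-C-prenyl isomer is expected, and one equivalent of bromide limits double prenylation.

Step 2
Reactants: 3 2,4,6-trihydroxy-3-prenylbenzaldehyde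
Product: 4 4,6-bis(tert-butyldimethylsilyloxy)-2-hydroxy-3-(3-methylbut-2-en-1-yl)benzaldehyde (free OH between CHO and prenyl)
Conditions: TBSCl (2.1 equiv), imidazole, CH2Cl2, 0 °C
Reagents that add atoms: tert-butyldimethylsilyl chloride, CC(C)(C)[Si](C)(C)Cl
Why: In this phenol silylation the para OH and the ortho OH next to a ring hydrogen should react first, while the OH flanked by CHO and prenyl is hydrogen-bonded to the carbonyl and hindered on both sides and should stay free.

Step 3
Reactants: 5 3-bromo-4-methoxybenzaldehyde
Product: 6 2-bromo-1-methoxy-4-vinylbenzene (3-bromo-4-methoxystyrene)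
Conditions: Ph3PCH3Br, KOtBu, THF, 0 °C to rt
Reagents that add atoms: methyltriphenylphosphonium bromide, C[P+](c1ccccc1)(c1ccccc1)c1ccccc1.[Br-]
Why: Wittig methylenation of an aromatic aldehyde, to which the aryl bromide and the methyl ether are inert.

Step 4
Reactants: 6 2-bromo-1-methoxy-4-vinylbenzene; 2 prenyl bromide
Product: 8 4-methoxy-3-prenylstyrene, via aryl Grignard reagent 7 (not isolated)
Conditions: Mg, LiCl, THF, rt; then CuI (10 mol%), 2, −20 °C to rt
Reagents that add atoms: none
Why: Magnesium insertion into the aryl bromide (vinylaryl Grignard reagents are stable in THF) is followed by copper-catalysed allylic substitution, which with aryl nucleophiles and prenyl bromide takes place at the unhindered CH2 terminus and gives the linear prenyl arene.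

Step 5
Reactants: 4 4,6-bis(tert-butyldimethylsilyloxy)-2-hydroxy-3-prenylbenzaldehyde; 8 4-methoxy-3-prenylstyrene
Product: 11 (2S)-5,7-bis(tert-butyldimethylsilyloxy)-4-methoxy-2-[4-methoxy-3-prenylphenyl]-8-prenylchroman (C4 epimers), via dimethyl acetal 9 (not isolated), via methoxy ortho-quinone methide 10 (not isolated)
Conditions: HC(OMe)3 (1.5 equiv), 3,3'-bis(2,4,6-triisopropylphenyl)-BINOL N-triflylphosphoramide (10 mol%) of the handedness that delivers (2S)-11, 8 (2 equiv, slow addition), 5 Å MS, toluene, −20 °C
Reagents that add atoms: trimethyl orthoformate, COC(OC)OC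
Why: Proposed new method: the chiral acid first catalyses acetal formation from the chelated aldehyde and trimethyl orthoformate and then removes methanol from acetal 9 to give the methoxy-substituted ortho-quinone methide 10 (O-protonated, it is the oxocarbenium ion), which stays hydrogen-bonded through the O1 oxygen to the chiral phosphoramide anion. The CH2 terminus of styrene 8 attacks the methide carbon (C3–C4) while the dienone oxygen closes on the benzylic carbon (O1–C2) in a concerted but asynchronous inverse-demand hetero-Diels–Alder reaction, so ring C closes in the [4+2] mode (in the stepwise limit a 6-exo-trig capture of the para-methoxybenzylic cation by the phenol oxygen), and the return of ring A to an arene drives it. The closest known reaction types are the chiral phosphoric acid and N-triflylphosphoramide catalysed [4+2] cycloadditions of aryl-substituted ortho-quinone methides (from ortho-hydroxybenzhydryl alcohols) with styrenes, the chiral Brønsted acid catalysed intramolecular [4+2] of alkoxy ortho-quinone methides made from salicylaldehydes, and the racemic Lewis acid catalysed three-component chroman synthesis from salicylaldehydes, trimethyl orthoformate and styrenes; the enantioselective intermolecular union of an alkoxy methide with a styrene is the part that has not been shown. C2 is controlled by the catalyst, whose anion sits on one face of the bound heterodiene and leaves the other open to an endo approach of the styrene aryl group under the 3,3'-aryl pocket, which should give 2S with the right catalyst antipode, while C4 forms under substrate control as an epimer mixture that converges in step 7. The step needs regio-, site- and chemoselectivity: regiochemistry follows from the polarity match (nucleophilic styrene CH2 to electrophilic methide carbon, charge at C2 stabilized by the para methoxy group), closure through the oxygen next to the prenyl group is enforced by the silyl ether on the other ortho oxygen, and the two trisubstituted prenyl alkenes are far less nucleophilic than the 4-methoxystyrene.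

Step 6
Reactants: 11 (2S)-5,7-bis(tert-butyldimethylsilyloxy)-4-methoxy-2-[4-methoxy-3-prenylphenyl]-8-prenylchroman
Product: 12 (2S)-5,7-bis(tert-butyldimethylsilyloxy)-2-[4-methoxy-3-prenylphenyl]-8-prenylchroman-4-ol (C4 epimers)
Conditions: PPTS (cat.), acetone/H2O (10:1), rt
Reagents that add atoms: water, O
Why: SN1 solvolysis, because the C4 methyl ether is benzylic and ortho/para to three ring A oxygens and should ionize under mild acid, with water in excess trapping the cation; no free phenol is present, so the prenyl groups cannot cyclize, and C2 is not involved.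

Step 7
Reactants: 12 (2S)-5,7-bis(tert-butyldimethylsilyloxy)-2-[4-methoxy-3-prenylphenyl]-8-prenylchroman-4-ol
Product: 13 (2S)-5,7-bis(tert-butyldimethylsilyloxy)-2-[4-methoxy-3-prenylphenyl]-8-prenylchroman-4-one
Conditions: Dess–Martin periodinane, NaHCO3, CH2Cl2, 0 °C to rt
Reagents that add atoms: none
Why: Dess–Martin oxidation of a secondary benzylic alcohol, in which both C4 epimers converge on one ketone and the buffered neutral medium leaves the alkenes, the silyl ethers and C2 untouched.

Step 8
Reactants: 13 (2S)-5,7-bis(tert-butyldimethylsilyloxy)-2-[4-methoxy-3-prenylphenyl]-8-prenylchroman-4-one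
Product: 14 (2S)-5,7-dihydroxy-2-[4-methoxy-3-prenylphenyl]-8-prenylchroman-4-one (target)
Conditions: TBAF, AcOH (1:1), THF, 0 °C
Reagents that add atoms: none
Why: Fluoride cleavage of aryl silyl ethers, with the acetic acid buffer keeping the medium from turning basic so that the flavanone should not open to the chalcone (retro-oxa-Michael) and C2 holds.

**Compound list**

1 | 2,4,6-trihydroxybenzaldehyde | O=Cc1c(O)cc(O)cc1O | starting material
2 | prenyl bromide (1-bromo-3-methylbut-2-ene) | CC(C)=CCBr | starting material
3 | 2,4,6-trihydroxy-3-(3-methylbut-2-en-1-yl)benzaldehyde | O=Cc1c(O)cc(O)c(CC=C(C)C)c1O | intermediate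
4 | 4,6-bis(tert-butyldimethylsilyloxy)-2-hydroxy-3-(3-methylbut-2-en-1-yl)benzaldehyde | O=Cc1c(O)c(CC=C(C)C)c(O[Si](C)(C)C(C)(C)C)cc1O[Si](C)(C)C(C)(C)C | intermediate
5 | 3-bromo-4-methoxybenzaldehyde | COc1ccc(C=O)cc1Br | starting material
6 | 2-bromo-1-methoxy-4-vinylbenzene | C=Cc1ccc(OC)c(Br)c1 | intermediate
7 | (2-methoxy-5-vinylphenyl)magnesium bromide | C=Cc1ccc(OC)c([Mg]Br)c1 | intermediate (not isolated)
8 | 1-methoxy-2-(3-methylbut-2-en-1-yl)-4-vinylbenzene (4-methoxy-3-prenylstyrene) | C=Cc1ccc(OC)c(CC=C(C)C)c1 | intermediate
9 | 2-(dimethoxymethyl)-3,5-bis(tert-butyldimethylsilyloxy)-6-prenylphenol | COC(OC)c1c(O)c(CC=C(C)C)c(O[Si](C)(C)C(C)(C)C)cc1O[Si](C)(C)C(C)(C)C | intermediate (not isolated)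
10 | 6-(methoxymethylene)-3,5-bis(tert-butyldimethylsilyloxy)-2-prenylcyclohexa-2,4-dien-1-one (methide geometry not defined) | COC=C1C(=O)C(CC=C(C)C)=C(O[Si](C)(C)C(C)(C)C)C=C1O[Si](C)(C)C(C)(C)C | intermediate (not isolated)
11 | (2S)-5,7-bis(tert-butyldimethylsilyloxy)-4-methoxy-2-[4-methoxy-3-prenylphenyl]-8-prenylchroman, C4 epimers (C4 left undefined on purpose) | COc1ccc([C@@H]2CC(OC)c3c(O[Si](C)(C)C(C)(C)C)cc(O[Si](C)(C)C(C)(C)C)c(CC=C(C)C)c3O2)cc1CC=C(C)C | intermediate
12 | (2S)-5,7-bis(tert-butyldimethylsilyloxy)-2-[4-methoxy-3-prenylphenyl]-8-prenylchroman-4-ol, C4 epimers | COc1ccc([C@@H]2CC(O)c3c(O[Si](C)(C)C(C)(C)C)cc(O[Si](C)(C)C(C)(C)C)c(CC=C(C)C)c3O2)cc1CC=C(C)C | intermediate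
13 | (2S)-5,7-bis(tert-butyldimethylsilyloxy)-2-[4-methoxy-3-prenylphenyl]-8-prenylchroman-4-one | COc1ccc([C@@H]2CC(=O)c3c(O[Si](C)(C)C(C)(C)C)cc(O[Si](C)(C)C(C)(C)C)c(CC=C(C)C)c3O2)cc1CC=C(C)C | intermediate
14 | (2S)-5,7-dihydroxy-2-[4-methoxy-3-prenylphenyl]-8-prenylchroman-4-one | COc1ccc([C@@H]2CC(=O)c3c(O)cc(O)c(CC=C(C)C)c3O2)cc1CC=C(C)C | target

**Step count**

Total steps: 8. Longest linear sequence: 6 steps (1, 2, 5, 6, 7, 8 from compound 1; equally 3, 4, 5, 6, 7, 8 from compound 5).

**Steps most likely to fail**

1. Step 5 (proposed new method).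
 - What may go wrong: facial discrimination may be poor, because only the heterodiene is held by the catalyst and the styrene has no binding group. The acid may start cationic oligomerization of the electron-rich styrene. The product may re-ionize at C4 and add a second styrene. The prenyl group of 4 may cyclize onto the free phenol before the cycloaddition.
 - Fallback (known chemistry), setting out from 4 and 8: the racemic three-component chroman synthesis with trimethyl orthoformate under Sc(OTf)3 catalysis in CH2Cl2 gives racemic 5,7-bis(tert-butyldimethylsilyloxy)-4-methoxy-2-[4-methoxy-3-prenylphenyl]-8-prenylchroman F1. Hydrolysis as in step 6 gives the racemic flavan-4-ol F2, and Dess–Martin oxidation as in step 7 gives the racemic bis-silyl flavanone F3. F3 is then resolved by kinetic resolution through Noyori-type asymmetric transfer hydrogenation (Ru(II)–TsDPEN, HCO2H/Et3N), with the catalyst enantiomer that reduces the (R)-ketone. The (R)-ketone becomes the cis-(2R,4R)-flavan-4-ol F4, which is removed by chromatography, and the unreacted (S)-ketone is compound 13, where the route resumes.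

2. Step 2.
 - What may go wrong: the silyl group may go to the wrong ortho oxygen, or to all three oxygens, and a regioisomer would lead on to the 6-prenyl series.
 - Fallback, setting out from 1 (it also replaces the direct C-prenylation of step 1): bis-silylation of the symmetric aldehyde 1 (TBSCl, imidazole) gives 2-hydroxy-4,6-bis(tert-butyldimethylsilyloxy)benzaldehyde F5, for which only one constitution is possible. Copper-catalysed etherification of the remaining phenol with 2-methylbut-3-yn-2-yl methyl carbonate (CuCl2 cat., DBU, MeCN, 0 °C) gives the 1,1-dimethylpropargyl ether F6. Lindlar semi-hydrogenation gives the 1,1-dimethylallyl ether F7. Aromatic Claisen rearrangement on heating in toluene moves the allyl unit, with allylic transposition, to the only free ortho carbon; this gives the linear prenyl group next to the regenerated chelated phenol, which is compound 4.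

3. Step 4.
 - What may go wrong: attack at the γ-carbon of prenyl bromide would give the reverse-prenyl isomer, the aryl-metal may homocouple, and the vinyl group may polymerize during magnesium insertion.
 - Fallback, setting out from 6, with the polarity reversed so that no aryl-metal is made next to the vinyl group: prenylzinc bromide F8 is prepared from 2 with zinc dust and LiCl in THF and coupled with aryl bromide 6 in a linear-selective palladium-catalysed Negishi reaction (Pd(OAc)2, CPhos-type biarylphosphine, THF, rt). This gives compound 8 directly.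

**Further compounds**

F1 | step 5 | racemic 5,7-bis(tert-butyldimethylsilyloxy)-4-methoxy-2-[4-methoxy-3-prenylphenyl]-8-prenylchroman | COc1ccc(C2CC(OC)c3c(O[Si](C)(C)C(C)(C)C)cc(O[Si](C)(C)C(C)(C)C)c(CC=C(C)C)c3O2)cc1CC=C(C)C
F2 | step 5 | racemic 5,7-bis(tert-butyldimethylsilyloxy)-2-[4-methoxy-3-prenylphenyl]-8-prenylchroman-4-ol | COc1ccc(C2CC(O)c3c(O[Si](C)(C)C(C)(C)C)cc(O[Si](C)(C)C(C)(C)C)c(CC=C(C)C)c3O2)cc1CC=C(C)C
F3 | step 5 | racemic 5,7-bis(tert-butyldimethylsilyloxy)-2-[4-methoxy-3-prenylphenyl]-8-prenylchroman-4-one | COc1ccc(C2CC(=O)c3c(O[Si](C)(C)C(C)(C)C)cc(O[Si](C)(C)C(C)(C)C)c(CC=C(C)C)c3O2)cc1CC=C(C)C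
F4 | step 5 | (2R,4R)-5,7-bis(tert-butyldimethylsilyloxy)-2-[4-methoxy-3-prenylphenyl]-8-prenylchroman-4-ol (2,4-cis) | COc1ccc([C@H]2C[C@@H](O)c3c(O[Si](C)(C)C(C)(C)C)cc(O[Si](C)(C)C(C)(C)C)c(CC=C(C)C)c3O2)cc1CC=C(C)C
F5 | step 2 | 2-hydroxy-4,6-bis(tert-butyldimethylsilyloxy)benzaldehyde | O=Cc1c(O)cc(O[Si](C)(C)C(C)(C)C)cc1O[Si](C)(C)C(C)(C)C
F6 | step 2 | 2-(2-methylbut-3-yn-2-yloxy)-4,6-bis(tert-butyldimethylsilyloxy)benzaldehyde | O=Cc1c(OC(C)(C)C#C)cc(O[Si](C)(C)C(C)(C)C)cc1O[Si](C)(C)C(C)(C)C
F7 | step 2 | 2-(2-methylbut-3-en-2-yloxy)-4,6-bis(tert-butyldimethylsilyloxy)benzaldehyde | O=Cc1c(OC(C)(C)C=C)cc(O[Si](C)(C)C(C)(C)C)cc1O[Si](C)(C)C(C)(C)C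
F8 | step 4 | prenylzinc bromide | CC(C)=CC[Zn]Br
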